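**Retrosynthetic overview**

- The strategy rests on the two 3-methylbut-2-enyl chains on C6 and C8 of ring A, which flank the C7 hydroxyl. Each ends in a Me2C=CH unit two carbons from the ring, so each is an allyl group whose terminal CH2 has been exchanged for CMe2.
- Key disconnection: both trisubstituted C=C bonds, by twofold cross-metathesis of 6,8-diallyl-7,4'-dihydroxyisoflavone with 2-methylbut-2-ene.
- The two allyl groups are traced back to O7 allyl ethers: Claisen rearrangement to C8, renewed allylation of O7, then a second Claisen rearrangement to C6, the only ortho position left.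
- No ring is formed in the route: rings A, B and C come intact from daidzein.

Key step: step 5

Remark on the chemistry: the target has no stereocentre and each new alkene carries two identical methyl groups, so nothing stereochemical has to be set; daidzein, allyl bromide and 2-methylbut-2-ene are taken as commercial.

**Step 1**
Reactants: 1 daidzein (7-hydroxy-3-(4-hydroxyphenyl)-4H-chromen-4-one); 2 allyl bromide (3-bromoprop-1-ene)
Product: 3 7-(allyloxy)-3-(4-hydroxyphenyl)-4H-chromen-4-one (7-O-allyldaidzein)
Conditions: K2CO3 (1.0 equiv), allyl bromide (1.05 equiv), DMF, rt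
Reagents that add atoms: allyl bromide, C=CCBr
Why: Williamson ether synthesis; the 7-OH is para to the C4 carbonyl (a vinylogous carboxylic acid, roughly two pKa units more acidic than the 4'-OH), so one equivalent of carbonate should form essentially only the 7-phenoxide, which is allylated while the 4'-OH stays free.

**Step 2**
Reactants: 3 7-(allyloxy)-3-(4-hydroxyphenyl)-4H-chromen-4-one
Product: 5 8-allyl-7-hydroxy-3-(4-hydroxyphenyl)-4H-chromen-4-one (8-allyldaidzein), via C8 ortho-dienone 4 (not isolated)
Conditions: N,N-diethylaniline, 200–210 °C, Ar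
Reagents that add atoms: none
Why: Aromatic Claisen rearrangement; the [3,3]-sigmatropic shift should run across the C7–C8 bond, which has the higher double-bond character in the benzopyranone, and dienone 4 then tautomerises to the phenol; a minor share of migration to C6 would do no harm, because both regioisomers lead to the same diallyl compound after steps 3 and 4.

**Step 3**
Reactants: 5 8-allyl-7-hydroxy-3-(4-hydroxyphenyl)-4H-chromen-4-one; 2 allyl bromide
Product: 6 8-allyl-7-(allyloxy)-3-(4-hydroxyphenyl)-4H-chromen-4-one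
Conditions: KHCO3 (1.5 equiv), allyl bromide (1.2 equiv), DMF, 50 °C
Reagents that add atoms: allyl bromide, C=CCBr
Why: Williamson ether synthesis under hydrogencarbonate control; the weak base should ionise only the vinylogous-acid 7-OH (still the more acidic phenol despite the ortho allyl group) and not the 4'-OH, as in the selective alkylation of a phenol para to a carbonyl group beside an ordinary phenol.

**Step 4**
Reactants: 6 8-allyl-7-(allyloxy)-3-(4-hydroxyphenyl)-4H-chromen-4-one
Product: 8 6,8-diallyl-7-hydroxy-3-(4-hydroxyphenyl)-4H-chromen-4-one, via C6 ortho-dienone 7 (not isolated)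
Conditions: N,N-diethylaniline, 210 °C, Ar
Reagents that add atoms: none
Why: Aromatic Claisen rearrangement; with C8 occupied, C6 is the only ortho position that carries hydrogen, so only dienone 7 can tautomerise to a phenol (migration to C8 is reversible and unproductive), as in the rearrangement of 8-substituted 7-allyloxycoumarins to their 6-allyl isomers.

**Step 5**
Reactants: 8 6,8-diallyl-7-hydroxy-3-(4-hydroxyphenyl)-4H-chromen-4-one; 9 2-methylbut-2-ene
Product: 12 7-hydroxy-3-(4-hydroxyphenyl)-6,8-bis(3-methylbut-2-en-1-yl)-4H-chromen-4-one, via 8-allyl-6-prenyl isoflavone 10 (not isolated), via 6-allyl-8-prenyl isoflavone 11 (not isolated)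
Conditions: RuCl2(=CHPh)(H2IMes)(PCy3) (second-generation Grubbs catalyst, 2 × 5 mol %), 1,4-benzoquinone (10 mol %), 2-methylbut-2-ene/CH2Cl2 1:1, sealed tube, 40 °C
Reagents that add atoms: 2-methylbut-2-ene, CC=C(C)C
Why: Olefin cross-metathesis by the Chauvin mechanism: the benzylidene complex loses PCy3, and the 14-electron alkylidene RuCl2(=CHR)(H2IMes) undergoes [2+2] cycloaddition and cycloreversion with each monosubstituted allyl alkene and with 2-methylbut-2-ene, so that each terminal CH2 is exchanged for an isopropylidene group and leaves with the ethylidene half of the reagent as propene. The closest known reaction type is the ruthenium-catalysed cross-metathesis of allylarenes and ortho-allylphenols with 2-methylbut-2-ene to prenylarenes. No ring is closed and no stereocentre is formed, and each new C=C bond bears two identical methyl groups, so there is no E/Z question. The step needs chemoselectivity for cross-metathesis over homodimerisation and over migration of the allyl double bonds into conjugation with ring A: the large excess of the alkene partner, used as co-solvent, should outcompete self-metathesis, 1,4-benzoquinone should intercept catalyst-derived hydride species, and the trisubstituted prenyl alkenes are too hindered to re-enter the cycle, so the mono-exchanged compounds 10 and 11 should both funnel to 12. The electron-poor trisubstituted C2=C3 bond of ring C and the two free phenols should be left alone by the catalyst.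

**Compound list**

1 | daidzein, 7-hydroxy-3-(4-hydroxyphenyl)-4H-chromen-4-one | O=c1c(-c2ccc(O)cc2)coc2cc(O)ccc12 | starting material
2 | allyl bromide, 3-bromoprop-1-ene | C=CCBr | starting material
3 | 7-(allyloxy)-3-(4-hydroxyphenyl)-4H-chromen-4-one | C=CCOc1ccc2c(=O)c(-c3ccc(O)cc3)coc2c1 | intermediate
4 | C8 ortho-dienone (racemic, not isolated), 8-allyl-3-(4-hydroxyphenyl)-4H-chromene-4,7(8H)-dione | C=CCC1C(=O)C=CC2=C1OC=C(c3ccc(O)cc3)C2=O | intermediate
5 | 8-allyl-7-hydroxy-3-(4-hydroxyphenyl)-4H-chromen-4-one | C=CCc1c(O)ccc2c(=O)c(-c3ccc(O)cc3)coc12 | intermediate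
6 | 8-allyl-7-(allyloxy)-3-(4-hydroxyphenyl)-4H-chromen-4-one | C=CCOc1ccc2c(=O)c(-c3ccc(O)cc3)coc2c1CC=C | intermediate
7 | C6 ortho-dienone (racemic, not isolated), 6,8-diallyl-3-(4-hydroxyphenyl)-4H-chromene-4,7(6H)-dione | C=CCC1C=C2C(=O)C(c3ccc(O)cc3)=COC2=C(CC=C)C1=O | intermediate
8 | 6,8-diallyl-7-hydroxy-3-(4-hydroxyphenyl)-4H-chromen-4-one | C=CCc1cc2c(=O)c(-c3ccc(O)cc3)coc2c(CC=C)c1O | intermediate
9 | 2-methylbut-2-ene | CC=C(C)C | starting material
10 | 8-allyl-7-hydroxy-3-(4-hydroxyphenyl)-6-(3-methylbut-2-en-1-yl)-4H-chromen-4-one (not isolated) | CC(C)=CCc1cc2c(=O)c(-c3ccc(O)cc3)coc2c(CC=C)c1O | intermediate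
11 | 6-allyl-7-hydroxy-3-(4-hydroxyphenyl)-8-(3-methylbut-2-en-1-yl)-4H-chromen-4-one (not isolated) | C=CCc1cc2c(=O)c(-c3ccc(O)cc3)coc2c(CC=C(C)C)c1O | intermediate
12 | 7-hydroxy-3-(4-hydroxyphenyl)-6,8-bis(3-methylbut-2-en-1-yl)-4H-chromen-4-one (7,4'-dihydroxy-6,8-diprenylisoflavone) | CC(C)=CCc1cc2c(=O)c(-c3ccc(O)cc3)coc2c(CC=C(C)C)c1O | target

Total step count: 5
Longest linear sequence: 5 steps

**Steps most likely to fail**

1. Step 5. The allyl double bonds may migrate into conjugation with ring A through hydride species formed as the catalyst decays at the acidic 7-OH, and the reaction may stall after only one of the two alkene exchanges. The fallback sets out from 8 and comes back at 12; it forms the same two C=C bonds from an aldehyde and a phosphorus ylide, so no metathesis catalyst is involved. Both phenols of 8 are silylated (TBSCl, imidazole, DMF, 40 °C) to 6,8-diallyl-7-(tert-butyldimethylsilyloxy)-3-[4-(tert-butyldimethylsilyloxy)phenyl]-4H-chromen-4-one F1. Lemieux–Johnson cleavage of both terminal alkenes (OsO4 cat., NaIO4, 2,6-lutidine, dioxane/H2O, rt; the electron-poor C2=C3 bond should react far more slowly) should give 2,2'-{7-(tert-butyldimethylsilyloxy)-3-[4-(tert-butyldimethylsilyloxy)phenyl]-4-oxo-4H-chromene-6,8-diyl}diacetaldehyde F2, which is used crude. Twofold Wittig olefination with the ylide from isopropyltriphenylphosphonium iodide and n-BuLi (THF, −78 °C to 0 °C) should give 7-(tert-butyldimethylsilyloxy)-3-[4-(tert-butyldimethylsilyloxy)phenyl]-6,8-bis(3-methylbut-2-en-1-yl)-4H-chromen-4-one F3. Bu4NF buffered with AcOH (THF, 0 °C) then frees both phenols to give 12.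

2. Step 3. Site selectivity between the two phenols may erode, with alkylation at O4' and double allylation, because the 8-allyl group shields O7 and narrows the acidity gap. The fallback sets out from 3, where the 4'-OH is the only free hydroxyl, and comes back at 8. Silylation of 3 (TIPSCl, imidazole, DMF, rt) gives 7-(allyloxy)-3-[4-(triisopropylsilyloxy)phenyl]-4H-chromen-4-one F4. Claisen rearrangement (N,N-diethylaniline, 200–210 °C) should give 8-allyl-7-hydroxy-3-[4-(triisopropylsilyloxy)phenyl]-4H-chromen-4-one F5, whose single free phenol is allylated without ambiguity (allyl bromide, K2CO3, acetone, reflux) to 8-allyl-7-(allyloxy)-3-[4-(triisopropylsilyloxy)phenyl]-4H-chromen-4-one F6. A second Claisen rearrangement (N,N-diethylaniline, 210 °C) should give 6,8-diallyl-7-hydroxy-3-[4-(triisopropylsilyloxy)phenyl]-4H-chromen-4-one F7, and Bu4NF (THF, 0 °C) removes the silyl group to give 8.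

3. Step 4. Migration across the C6–C7 bond of low double-bond character may be slow, so that at the temperature required the freed 7-OH adds to a neighbouring allyl double bond (closure to a 2-methyl-2,3-dihydrobenzofuran) or the phenol degrades. The fallback sets out from 6 and comes back at 8; it runs the rearrangement as an acylative Claisen reaction, so that the phenol is capped as soon as it is formed. Acetylation of 6 (Ac2O, pyridine, rt) gives 4-[8-allyl-7-(allyloxy)-4-oxo-4H-chromen-3-yl]phenyl acetate F8. Heating F8 in N,N-diethylaniline with Ac2O (sealed tube, 210 °C) should give 6,8-diallyl-3-(4-acetoxyphenyl)-4-oxo-4H-chromen-7-yl acetate F9. Mild methanolysis (K2CO3, MeOH, 0 °C) then gives 8.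

**Further compounds**

F1 | step 5 | 6,8-diallyl-7-(tert-butyldimethylsilyloxy)-3-[4-(tert-butyldimethylsilyloxy)phenyl]-4H-chromen-4-one | C=CCc1cc2c(=O)c(-c3ccc(O[Si](C)(C)C(C)(C)C)cc3)coc2c(CC=C)c1O[Si](C)(C)C(C)(C)C
F2 | step 5 | 2,2'-{7-(tert-butyldimethylsilyloxy)-3-[4-(tert-butyldimethylsilyloxy)phenyl]-4-oxo-4H-chromene-6,8-diyl}diacetaldehyde | O=CCc1cc2c(=O)c(-c3ccc(O[Si](C)(C)C(C)(C)C)cc3)coc2c(CC=O)c1O[Si](C)(C)C(C)(C)C
F3 | step 5 | 7-(tert-butyldimethylsilyloxy)-3-[4-(tert-butyldimethylsilyloxy)phenyl]-6,8-bis(3-methylbut-2-en-1-yl)-4H-chromen-4-one | CC(C)=CCc1cc2c(=O)c(-c3ccc(O[Si](C)(C)C(C)(C)C)cc3)coc2c(CC=C(C)C)c1O[Si](C)(C)C(C)(C)C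
F4 | step 3 | 7-(allyloxy)-3-[4-(triisopropylsilyloxy)phenyl]-4H-chromen-4-one | C=CCOc1ccc2c(=O)c(-c3ccc(O[Si](C(C)C)(C(C)C)C(C)C)cc3)coc2c1
F5 | step 3 | 8-allyl-7-hydroxy-3-[4-(triisopropylsilyloxy)phenyl]-4H-chromen-4-one | C=CCc1c(O)ccc2c(=O)c(-c3ccc(O[Si](C(C)C)(C(C)C)C(C)C)cc3)coc12
F6 | step 3 | 8-allyl-7-(allyloxy)-3-[4-(triisopropylsilyloxy)phenyl]-4H-chromen-4-one | C=CCOc1ccc2c(=O)c(-c3ccc(O[Si](C(C)C)(C(C)C)C(C)C)cc3)coc2c1CC=C
F7 | step 3 | 6,8-diallyl-7-hydroxy-3-[4-(triisopropylsilyloxy)phenyl]-4H-chromen-4-one | C=CCc1cc2c(=O)c(-c3ccc(O[Si](C(C)C)(C(C)C)C(C)C)cc3)coc2c(CC=C)c1O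
F8 | step 4 | 4-[8-allyl-7-(allyloxy)-4-oxo-4H-chromen-3-yl]phenyl acetate | C=CCOc1ccc2c(=O)c(-c3ccc(OC(C)=O)cc3)coc2c1CC=C
F9 | step 4 | 6,8-diallyl-3-(4-acetoxyphenyl)-4-oxo-4H-chromen-7-yl acetate | C=CCc1cc2c(=O)c(-c3ccc(OC(C)=O)cc3)coc2c(CC=C)c1OC(C)=O
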